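**Assumption:** compounds 1, 3, 6 and 12 are taken as catalogue chemicals; by CIP (2,6-dimethoxyaryl > 4-methoxyphenyl > CH2 > H) the stereocentre in the target SMILES is S.

## Retrosynthetic overview

1. Target 16 ⇐ diacetate 13 by lipase-catalysed double deacetylation (last step, neutral conditions).
2. 13 ⇐ aryl bromide 11 + 4-acetoxystyrene 12 by a Heck reaction that builds the E-stilbene.
3. 11 ⇐ ketone 7 by MOM removal, ionic hydrogenation of C=O to CH2, and acetylation.
4. 7 ⇐ chalcone 5 + boronic acid 6 by Rh/chiral-diene asymmetric 1,4-arylation (sets the only stereocentre); 5 ⇐ aldehyde 3 + acetophenone 2 by Claisen–Schmidt condensation.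
5. No ring is formed. All four benzene rings are bought and joined in the order 3 + 2, then 6, then 12.

## Route

**Step 1**
Reactants: 1 1-(4-hydroxy-2-methoxyphenyl)ethan-1-one
Product: 2 1-[2-methoxy-4-(methoxymethoxy)phenyl]ethan-1-one
Conditions: MOMCl (1.3 equiv), K2CO3 (2 equiv), acetone, 0 °C → rt
Reagents that add atoms: chloromethyl methyl ether (MOMCl), COCCl
Why: Williamson-type O-alkylation of the acidic para-acyl phenol gives a MOM acetal that is stable to the hydroxide used in steps 2 and 3.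

**Step 2**
Reactants: 2 1-[2-methoxy-4-(methoxymethoxy)phenyl]ethan-1-one; 3 4-bromo-2,6-dimethoxybenzaldehyde
Product: 5 (2E)-3-(4-bromo-2,6-dimethoxyphenyl)-1-[2-methoxy-4-(methoxymethoxy)phenyl]prop-2-en-1-one, via aldol adduct 4 (not isolated)
Conditions: KOH (3 equiv, 50% aq.), EtOH, rt, 24 h
Reagents that add atoms: none
Why: Claisen–Schmidt (crossed aldol) condensation of a non-enolisable aldehyde with a methyl ketone, where E1cB dehydration of the transient racemic aldol gives the conjugated E-enone and the aryl bromide and MOM ether are inert to hydroxide.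

**Step 3**
Reactants: 5 (2E)-3-(4-bromo-2,6-dimethoxyphenyl)-1-[2-methoxy-4-(methoxymethoxy)phenyl]prop-2-en-1-one; 6 (4-methoxyphenyl)boronic acid
Product: 7 (3S)-3-(4-bromo-2,6-dimethoxyphenyl)-3-(4-methoxyphenyl)-1-[2-methoxy-4-(methoxymethoxy)phenyl]propan-1-one
Conditions: 6 (2.5 equiv), [RhCl(C2H4)2]2 (2.5 mol%), (R,R)-Ph-bod* (5.5 mol%), KOH (0.5 equiv, aq.), 1,4-dioxane/H2O 10:1, 50 °C
Reagents that add atoms: none
Why: Hayashi–Miyaura Rh(I)-catalysed asymmetric 1,4-addition, in which the aryl–Rh(diene) species carbometalates the enone and the C2-symmetric (R,R)-diene is expected to direct anisyl transfer to the Re face of C-β to give the S centre (sense and ee to be confirmed by chiral HPLC on the first run, since the (S,S)-ligand gives ent-7), while ArBr and MOM are inert to Rh(I) and aqueous KOH.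

**Step 4**
Reactants: 7 (3S)-3-(4-bromo-2,6-dimethoxyphenyl)-3-(4-methoxyphenyl)-1-[2-methoxy-4-(methoxymethoxy)phenyl]propan-1-one
Product: 8 (3S)-3-(4-bromo-2,6-dimethoxyphenyl)-1-(4-hydroxy-2-methoxyphenyl)-3-(4-methoxyphenyl)propan-1-one
Conditions: 3 M aq. HCl, MeOH/THF 2:1, 50 °C
Reagents that add atoms: none
Why: Acid-catalysed acetal exchange (MOM transfer to methanol) frees the phenol without touching the aryl methyl ethers, the aryl bromide or the non-epimerisable β-diaryl stereocentre.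

**Step 5**
Reactants: 8 (3S)-3-(4-bromo-2,6-dimethoxyphenyl)-1-(4-hydroxy-2-methoxyphenyl)-3-(4-methoxyphenyl)propan-1-one
Product: 10 4-[(3S)-3-(4-bromo-2,6-dimethoxyphenyl)-3-(4-methoxyphenyl)propyl]-3-methoxyphenol, via benzylic alcohol 9 (not isolated)
Conditions: Et3SiH (4 equiv), TFA/CH2Cl2 1:2, 0 °C → rt; NaHCO3/MeOH work-up
Reagents that add atoms: none
Why: Ionic hydrogenation (Kursanov–Parnes) of an aryl ketone whose 2-methoxy-4-hydroxyphenyl ring strongly stabilises the benzylic cation, so excess silane traps it faster than any cyclisation and the remote stereocentre is not involved.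

**Step 6**
Reactants: 10 4-[(3S)-3-(4-bromo-2,6-dimethoxyphenyl)-3-(4-methoxyphenyl)propyl]-3-methoxyphenol
Product: 11 4-[(3S)-3-(4-bromo-2,6-dimethoxyphenyl)-3-(4-methoxyphenyl)propyl]-3-methoxyphenyl acetate
Conditions: Ac2O (1.5 equiv), DMAP (5 mol%), pyridine, rt
Reagents that add atoms: acetic anhydride, CC(=O)OC(C)=O
Why: DMAP-catalysed O-acylation gives the phenol the same acetate mask as the styrene partner, so one enzymatic step can release both phenols at the end.

**Step 7**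
Reactants: 11 4-[(3S)-3-(4-bromo-2,6-dimethoxyphenyl)-3-(4-methoxyphenyl)propyl]-3-methoxyphenyl acetate; 12 4-ethenylphenyl acetate
Product: 13 4-[(3S)-3-{4-[(E)-2-(4-acetoxyphenyl)ethenyl]-2,6-dimethoxyphenyl}-3-(4-methoxyphenyl)propyl]-3-methoxyphenyl acetate
Conditions: 12 (1.5 equiv), Pd2(dba)3 (2 mol%), [(t-Bu)3PH]BF4 (8 mol%), Cy2NMe (1.5 equiv), BHT (cat.), 1,4-dioxane, 80 °C
Reagents that add atoms: none
Why: Mizoroki–Heck reaction of an unhindered, electron-rich aryl bromide under Pd/P(t-Bu)3 catalysis, where β-arylation of the styrene and syn-β-hydride elimination give the E-stilbene and the non-nucleophilic amine base leaves both aryl acetates intact.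

**Step 8**
Reactants: 13 4-[(3S)-3-{4-[(E)-2-(4-acetoxyphenyl)ethenyl]-2,6-dimethoxyphenyl}-3-(4-methoxyphenyl)propyl]-3-methoxyphenyl acetate
Product: 16 4-[(3S)-3-{4-[(E)-2-(4-hydroxyphenyl)ethenyl]-2,6-dimethoxyphenyl}-3-(4-methoxyphenyl)propyl]-3-methoxyphenol, via arm-acetate monoacetate 14 (not isolated), via stilbene-acetate monoacetate 15 (not isolated)
Conditions: immobilised Candida antarctica lipase B (Novozym 435, a lipase, EC 3.1.1.3), n-BuOH (10 equiv), MTBE, 45 °C; filter off enzyme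
Reagents that add atoms: none
Why: Lipase-catalysed transesterification (serine-hydrolase acyl-enzyme mechanism) transfers both unhindered aryl acetyl groups to n-butanol under neutral conditions, so no oxidation-prone hydroxystilbene phenolate forms and the methyl ethers, E-alkene and stereocentre are untouched.

## Compound list

1 | 1-(4-hydroxy-2-methoxyphenyl)ethan-1-one | CC(=O)c1ccc(O)cc1OC | starting material
2 | 1-[2-methoxy-4-(methoxymethoxy)phenyl]ethan-1-one | CC(=O)c1ccc(OCOC)cc1OC | intermediate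
3 | 4-bromo-2,6-dimethoxybenzaldehyde | COc1cc(Br)cc(OC)c1C=O | starting material
4 | 3-(4-bromo-2,6-dimethoxyphenyl)-3-hydroxy-1-[2-methoxy-4-(methoxymethoxy)phenyl]propan-1-one (racemic, transient; its stereocentre is erased on dehydration) | COCOc1ccc(C(=O)CC(O)c2c(OC)cc(Br)cc2OC)c(OC)c1 | intermediate
5 | (2E)-3-(4-bromo-2,6-dimethoxyphenyl)-1-[2-methoxy-4-(methoxymethoxy)phenyl]prop-2-en-1-one | COCOc1ccc(C(=O)/C=C/c2c(OC)cc(Br)cc2OC)c(OC)c1 | intermediate
6 | (4-methoxyphenyl)boronic acid | COc1ccc(B(O)O)cc1 | starting material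
7 | (3S)-3-(4-bromo-2,6-dimethoxyphenyl)-3-(4-methoxyphenyl)-1-[2-methoxy-4-(methoxymethoxy)phenyl]propan-1-one | COc1ccc([C@H](CC(=O)c2ccc(OCOC)cc2OC)c2c(OC)cc(Br)cc2OC)cc1 | intermediate
8 | (3S)-3-(4-bromo-2,6-dimethoxyphenyl)-1-(4-hydroxy-2-methoxyphenyl)-3-(4-methoxyphenyl)propan-1-one | COc1ccc([C@H](CC(=O)c2ccc(O)cc2OC)c2c(OC)cc(Br)cc2OC)cc1 | intermediate
9 | (3S)-3-(4-bromo-2,6-dimethoxyphenyl)-1-(4-hydroxy-2-methoxyphenyl)-3-(4-methoxyphenyl)propan-1-ol (C1 epimer mixture, transient) | COc1ccc([C@H](CC(O)c2ccc(O)cc2OC)c2c(OC)cc(Br)cc2OC)cc1 | intermediate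
10 | 4-[(3S)-3-(4-bromo-2,6-dimethoxyphenyl)-3-(4-methoxyphenyl)propyl]-3-methoxyphenol | COc1ccc([C@H](CCc2ccc(O)cc2OC)c2c(OC)cc(Br)cc2OC)cc1 | intermediate
11 | 4-[(3S)-3-(4-bromo-2,6-dimethoxyphenyl)-3-(4-methoxyphenyl)propyl]-3-methoxyphenyl acetate | COc1ccc([C@H](CCc2ccc(OC(C)=O)cc2OC)c2c(OC)cc(Br)cc2OC)cc1 | intermediate
12 | 4-ethenylphenyl acetate (4-acetoxystyrene) | CC(=O)Oc1ccc(C=C)cc1 | starting material
13 | 4-[(3S)-3-{4-[(E)-2-(4-acetoxyphenyl)ethenyl]-2,6-dimethoxyphenyl}-3-(4-methoxyphenyl)propyl]-3-methoxyphenyl acetate | COc1ccc([C@H](CCc2ccc(OC(C)=O)cc2OC)c2c(OC)cc(/C=C/c3ccc(OC(C)=O)cc3)cc2OC)cc1 | intermediate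
14 | 4-[(3S)-3-{4-[(E)-2-(4-hydroxyphenyl)ethenyl]-2,6-dimethoxyphenyl}-3-(4-methoxyphenyl)propyl]-3-methoxyphenyl acetate | COc1ccc([C@H](CCc2ccc(OC(C)=O)cc2OC)c2c(OC)cc(/C=C/c3ccc(O)cc3)cc2OC)cc1 | intermediate
15 | 4-[(E)-2-{4-[(1S)-3-(4-hydroxy-2-methoxyphenyl)-1-(4-methoxyphenyl)propyl]-3,5-dimethoxyphenyl}ethenyl]phenyl acetate | COc1ccc([C@H](CCc2ccc(O)cc2OC)c2c(OC)cc(/C=C/c3ccc(OC(C)=O)cc3)cc2OC)cc1 | intermediate
16 | 4-[(3S)-3-{4-[(E)-2-(4-hydroxyphenyl)ethenyl]-2,6-dimethoxyphenyl}-3-(4-methoxyphenyl)propyl]-3-methoxyphenol (CNP0182684.1) | COc1ccc([C@H](CCc2ccc(O)cc2OC)c2c(OC)cc(/C=C/c3ccc(O)cc3)cc2OC)cc1 | target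

## Summary

Total step count: 8.
Longest linear sequence: 8 steps (1 → 2 → 5 → 7 → 8 → 10 → 11 → 13 → 16).

## Steps most likely to fail, with fallbacks

**Step 3 (Rh 1,4-arylation).** The β-aryl group carries two ortho methoxy groups and the aryl ketone is electron-rich, so rate, and with it ee, may be poor. The fallback sets out from 3 and comes back at 7. Wittig olefination of 3 with (triphenylphosphoranylidene)acetaldehyde (toluene, 80 °C) gives (2E)-3-(4-bromo-2,6-dimethoxyphenyl)prop-2-enal F1. This enal is a far more electrophilic and less encumbered acceptor, and it takes up 6 under [RhCl(C2H4)2]2/(R,R)-Ph-bod*, KOH, MeOH/H2O, 50 °C to give (3S)-3-(4-bromo-2,6-dimethoxyphenyl)-3-(4-methoxyphenyl)propanal F2. Separately, 4-bromo-3-methoxyphenol is converted with MOMCl/K2CO3 into 1-bromo-2-methoxy-4-(methoxymethoxy)benzene F3, and with Mg in THF into [2-methoxy-4-(methoxymethoxy)phenyl]magnesium bromide F4. F4 adds to F2 at −78 → 0 °C (the ArBr of F2 is inert) to give (3S)-3-(4-bromo-2,6-dimethoxyphenyl)-1-[2-methoxy-4-(methoxymethoxy)phenyl]-3-(4-methoxyphenyl)propan-1-ol F5 as a C1 epimer mixture. Dess–Martin oxidation of F5 gives 7, and the route continues with step 4.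

**Step 5 (ionic hydrogenation).** The benzylic cation could cyclise onto the anisyl ring to an indane, or reduction could stall at the carbinol. The fallback sets out from 8 and comes back at 10, and avoids any cation. Condensation of 8 with tosylhydrazide (EtOH, cat. AcOH, reflux) gives N'-[(3S)-3-(4-bromo-2,6-dimethoxyphenyl)-1-(4-hydroxy-2-methoxyphenyl)-3-(4-methoxyphenyl)propylidene]-4-methylbenzenesulfonohydrazide F6. Treatment of F6 with catecholborane (3 equiv, CHCl3, 0 °C → rt) and then NaOAc·3H2O at reflux (Kabalka variant of the Caglioti reduction) gives 10 through the diazene, with loss of N2 and sulfinate. The aryl bromide is untouched.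

**Step 7 (Heck reaction).** The electron-rich aryl bromide may undergo slow oxidative addition, and 4-acetoxystyrene may polymerise. The fallback sets out from 11 and comes back at 13, and reverses the roles of the partners. Stille vinylation of 11 with tributyl(vinyl)stannane (Pd(PPh3)4, toluene, 100 °C, neutral so the acetate survives) gives 4-[(3S)-3-(4-ethenyl-2,6-dimethoxyphenyl)-3-(4-methoxyphenyl)propyl]-3-methoxyphenyl acetate F7. A Heck reaction of F7 with the much more reactive 4-iodophenyl acetate (Pd(OAc)2, Et3N, MeCN, 80 °C) gives 13 as the E-stilbene.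

## Further compounds

F1 | step 3 | (2E)-3-(4-bromo-2,6-dimethoxyphenyl)prop-2-enal | COc1cc(Br)cc(OC)c1/C=C/C=O
F2 | step 3 | (3S)-3-(4-bromo-2,6-dimethoxyphenyl)-3-(4-methoxyphenyl)propanal | COc1ccc([C@H](CC=O)c2c(OC)cc(Br)cc2OC)cc1
F3 | step 3 | 1-bromo-2-methoxy-4-(methoxymethoxy)benzene | COCOc1ccc(Br)c(OC)c1
F4 | step 3 | [2-methoxy-4-(methoxymethoxy)phenyl]magnesium bromide | COCOc1ccc([Mg]Br)c(OC)c1
F5 | step 3 | (3S)-3-(4-bromo-2,6-dimethoxyphenyl)-1-[2-methoxy-4-(methoxymethoxy)phenyl]-3-(4-methoxyphenyl)propan-1-ol (C1 epimer mixture) | COc1ccc([C@H](CC(O)c2ccc(OCOC)cc2OC)c2c(OC)cc(Br)cc2OC)cc1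
F6 | step 5 | N'-[(3S)-3-(4-bromo-2,6-dimethoxyphenyl)-1-(4-hydroxy-2-methoxyphenyl)-3-(4-methoxyphenyl)propylidene]-4-methylbenzenesulfonohydrazide | COc1ccc([C@H](CC(=NNS(=O)(=O)c2ccc(C)cc2)c2ccc(O)cc2OC)c2c(OC)cc(Br)cc2OC)cc1
F7 | step 7 | 4-[(3S)-3-(4-ethenyl-2,6-dimethoxyphenyl)-3-(4-methoxyphenyl)propyl]-3-methoxyphenyl acetate | COc1ccc([C@H](CCc2ccc(OC(C)=O)cc2OC)c2c(OC)cc(C=C)cc2OC)cc1
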